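## The problem

The target, (3R)-3-[5,7-dihydroxy-2-(4-hydroxyphenyl)-4-oxo-4H-chromen-8-yl]-3-phenylpropanoic acid (12), is apigenin carrying a 2-carboxy-1-phenylethyl group on C8 of ring A. The flavone itself (rings A, C and B) needs no construction, since its tri-O-methyl ether can be bought. What has to be built is a three-carbon acid chain on C8, which must be told apart from the electronically similar C6, and a doubly benzylic carbon bearing phenyl. That carbon is the only stereocentre, so nothing in the molecule can relay chirality to it and a reagent or catalyst must set it. It lies β to the carboxyl and cannot be lost by enolisation, but strong acid could erode it by reversible dealkylation of the electron-rich ring A. Three functions need gentle handling. The γ-pyrone is opened by hot alkali, and in hot aqueous mineral acid it can open and re-close onto the 5-hydroxyl, which moves a C8 substituent to C6 (Wessely–Moser rearrangement). The polyphenol oxidises in air when deprotonated. The 7-hydroxyl and the carboxyl form a six-membered lactone readily, so the open acid must be isolated cold. The enabling feature is that the stereocentre is a prochiral benzylic CH2 before the phenyl is attached, two carbons from an amide carbonyl, where a bidentate directing group can hold palladium. Because C8 is flanked by C7–O and C8a–O1, ring A offers no ortho C–H to compete, and the freed 7-hydroxyl can later expel the directing group.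

## Retrosynthesis

**12 to 11.** The target is read as the hydrolysed form of the fused dihydrocoumarin 11, so the bond "cut" is the O7–C(=O) bond, re-formed in the backward sense. This is preferred to ending with hydrolysis of an amide or alkyl ester, which would need hot base or acid on the unprotected flavone. Lactone 11 is an activated aryl ester that hydroxide should open at 0 °C. The forward step needs only cold acidification so that the hydroxy acid does not close again.

**11 to 9 (through 10).** The lactone O7–C(=O) bond is exchanged for the amide N–C(=O) bond to 8-aminoquinoline, and the three phenols become methyl ethers. The auxiliary needed for the key step normally comes off only under harsh hydrolysis or after a separate activation. Here the 7-hydroxyl of triphenol 10 sits where a six-membered N→O acyl transfer can displace the amine under acid. Methyl ethers are chosen because the trimethyl ether is commercial and BBr3 cleaves them without water, so the pyrone is not opened. The forward reaction must demethylate three times and then lactonise without touching the stereocentre.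

**9 to 7 + 8.** This is the strategic cut, the C3–phenyl bond. The neighbouring cut, C3–C8, would need the di-ortho-substituted flavon-8-yl unit as the coupling partner, and hindered aryl iodides are poor partners in the tetravalent palladium manifold. Cutting inside the chain offers no asymmetric handle. The phenyl cut leaves the cheapest partner, iodobenzene 8, and an achiral amide 7. The forward reaction must choose between two enantiotopic benzylic hydrogens and stop after one arylation.

**7 to 5 + 6.** The amide N–C bond is cut to acid 5 and 8-aminoquinoline 6. This is a routine carbodiimide coupling and asks only for acylation of a weakly nucleophilic aniline.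

**5 to 4 to 2 + 3.** After ester hydrolysis (5 from 4), the C8–CH2 bond is cut to aryl iodide 2 and the zinc homoenolate 3. A Heck reaction followed by hydrogenation would cost a step and put a hydrogenation next to the pyrone double bond. A Friedel–Crafts alkylation would not distinguish C6 from C8. The forward Negishi coupling must work at an electron-rich iodide with two ortho substituents.

**2 to 1.** The C8–I bond is cut to commercial 5,7,4′-trimethoxyflavone 1. The forward iodination must go to C8 rather than C6, C3 or ring B, which is the known preference of fully O-methylated 5,7-dioxygenated flavones.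

## Roads not taken

**Alternative 1:** asymmetric cyclocarbonylation of a 1,1-diarylethene.
- **Cut:** the CH2–CO and O–CO bonds of a dihydrocoumarin, giving 5-methoxy-2-(1-phenylethenyl)benzene-1,3-diol A1 and CO.
- **Forward key step:** a divalent palladium hydride from Pd(OAc)2 and a chiral diphosphine adds to the alkene with hydrogen going to the diaryl carbon. CO inserts into the primary alkyl–palladium bond and a phenol captures the acyl, giving (4R)-5-hydroxy-7-methoxy-4-phenylchroman-2-one A2.
- **Merits:** one step forms two bonds, the lactone ring and the stereocentre. The two hydroxyls of A1 are equivalent, so ring closure has no regiochemical question. In bond-forming economy of the key step it is better than the chosen plan.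
- **Weak points:** enantioface selection requires the catalyst to tell phenyl from a 2,6-dihydroxyaryl group on the same alkene carbon, and asymmetric versions of this carbonylation are far less developed than the racemic one. A2 is also far from the target. Rings C and B must still be built on the lactone by C-acylation between the free hydroxyl and the methoxy group (with the other free ring position competing), strongly basic chalcone or diketone chemistry that opens the lactone, oxidative cyclisation and demethylation.
- **Comparison:** the flavone, bought ready-made in the chosen plan, becomes the main task and is built with the stereocentre already in place. The chosen plan forms only one bond in its key step but reaches 12 in seven steps from commercial 1.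

**Alternative 2:** Pechmann neoflavone, then copper hydride conjugate reduction.
- **Cut:** the benzylic C–H bond of the dihydrocoumarin, leading back to 5-(benzyloxy)-7-methoxy-4-phenyl-2H-chromen-2-one A3, made by Pechmann condensation and O-benzylation.
- **Forward key step:** a ligated monovalent copper hydride (Cu(OAc)2, a bulky chiral bisphosphine, a silane) delivers hydride to C4 and gives (4R)-5-(benzyloxy)-7-methoxy-4-phenylchroman-2-one A4.
- **Merits:** conjugate reduction of 4-arylcoumarins is among the most dependable ways to this kind of stereocentre. In predictability of the stereochemical outcome this road is better than an enantioselective methylene C–H arylation, whose ligand systems are less mature.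
- **Weak points:** the 5-benzyloxy group is peri to the 4-phenyl ring and crowds the carbon that receives hydride. The Pechmann ring closure can take either of two different positions ortho to a free hydroxyl. Protecting-group steps are added, and the same late flavone annulation on a base-sensitive lactone as in Alternative 1 remains.
- **Comparison:** the chosen plan sets against the more secure stereocontrol a shorter sequence, an intact flavone, no ring construction after the stereocentre, the option of raising the enantiomeric purity of 9 by crystallisation, and a conjugate-addition fallback.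

**Alternative 3:** late carbonyl-directed C5–H hydroxylation of a 5-deoxyflavone.
- **Cut:** the C5–O bond, leading back to (10R)-2-(4-methoxyphenyl)-10-phenyl-9,10-dihydro-4H,8H-pyrano[2,3-f]chromene-4,8-dione A5.
- **Forward key step:** divalent ruthenium from [RuCl2(p-cymene)]2, bound to the C4 carbonyl, cleaves C5–H through a five-membered ruthenacycle. PhI(OCOCF3)2 oxidises it and C–O reductive elimination gives the 5-hydroxy lactone A6 after loss of the trifluoroacetate.
- **Merits:** in a 7-oxygenated 5-deoxyflavone C8 is the only strongly activated ring-A position, so the C6/C8 question of the chosen plan does not arise. In that respect this road is better. The carbonyl is a built-in directing group, and the lactone masks both O7 and the carboxyl.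
- **Weak points:** the key step forms no C–C bond and sets no stereocentre, so the stereocentre needs a second catalytic asymmetric step elsewhere. A hypervalent iodine oxidant in strong acid meets a doubly benzylic methine C–H and an anisyl ring, and the phenol formed is more oxidisable than A5. The C5 oxygen, which compound 1 carries for free, has to be installed.
- **Comparison:** the chosen plan relies on the documented C8 preference of halogenation in 5,7-dimethoxyflavones, to be checked spectroscopically at 2. In return it needs no late oxidation and makes the stereocentre in its key step.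

Key step: step 5

Assumptions:
- Where the BINOL phosphoric acid is written in step 5, the antipode that gives the 3R amide 9 is meant.
- Compound 3 is used as the commercial 0.5 M solution in THF.

## Route

Step 1
Reactants: 1 5,7-dimethoxy-2-(4-methoxyphenyl)-4H-chromen-4-one (5,7,4′-trimethoxyflavone)
Product: 2 8-iodo-5,7-dimethoxy-2-(4-methoxyphenyl)-4H-chromen-4-one
Conditions: NIS (1.05 equiv), TFA (0.3 equiv), CH2Cl2, 0 °C → rt, dark
Reagents that add atoms: N-iodosuccinimide, O=C1CCC(=O)N1I
Why: Electrophilic aromatic iodination; fully O-methylated 5,7-dioxygenated flavones are halogenated at C8 (C6 lies between two methoxy groups and is favoured only with a free 5-hydroxyl), and C3 and ring B are much less nucleophilic; an NOE check on the remaining ring-A proton (contacts to both methoxy groups expected for H-6) would confirm the site.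

Step 2
Reactants: 2 8-iodo-5,7-dimethoxy-2-(4-methoxyphenyl)-4H-chromen-4-one; 3 (3-ethoxy-3-oxopropyl)zinc bromide
Product: 4 ethyl 3-[5,7-dimethoxy-2-(4-methoxyphenyl)-4-oxo-4H-chromen-8-yl]propanoate
Conditions: Pd(OAc)2 (3 mol %), SPhos (6 mol %), THF–NMP (4:1), 50 °C
Reagents that add atoms: none
Why: Negishi coupling of an ester-chelated zinc homoenolate with an aryl iodide; the bulky biaryl phosphine speeds oxidative addition at the hindered iodide and reductive elimination ahead of β-hydride elimination, and the alkylzinc halide does not add to the chromone carbonyl or enone.

Step 3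
Reactants: 4 ethyl 3-[5,7-dimethoxy-2-(4-methoxyphenyl)-4-oxo-4H-chromen-8-yl]propanoate
Product: 5 3-[5,7-dimethoxy-2-(4-methoxyphenyl)-4-oxo-4H-chromen-8-yl]propanoic acid
Conditions: LiOH·H2O (3 equiv), THF–H2O (3:1), rt; then 1 M HCl to pH 3
Reagents that add atoms: lithium hydroxide, [Li+].[OH-]
Why: Ester saponification by acyl–oxygen cleavage; the 2-aryl-γ-pyrone is opened only by hot concentrated alkali, so room-temperature hydroxide should leave the flavone intact.

Step 4
Reactants: 5 3-[5,7-dimethoxy-2-(4-methoxyphenyl)-4-oxo-4H-chromen-8-yl]propanoic acid; 6 quinolin-8-amine (8-aminoquinoline)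
Product: 7 3-[5,7-dimethoxy-2-(4-methoxyphenyl)-4-oxo-4H-chromen-8-yl]-N-(quinolin-8-yl)propanamide
Conditions: EDC·HCl (1.5 equiv), DMAP (0.3 equiv), CH2Cl2, rt
Reagents that add atoms: none
Why: Carbodiimide amide coupling through the O-acylisourea and the acylpyridinium ion, the usual way to acylate the weakly nucleophilic 8-aminoquinoline; no other nucleophile or acid-sensitive group is present.

Step 5
Reactants: 7 3-[5,7-dimethoxy-2-(4-methoxyphenyl)-4-oxo-4H-chromen-8-yl]-N-(quinolin-8-yl)propanamide; 8 iodobenzene
Product: 9 (3R)-3-[5,7-dimethoxy-2-(4-methoxyphenyl)-4-oxo-4H-chromen-8-yl]-3-phenyl-N-(quinolin-8-yl)propanamide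
Conditions: Pd(OAc)2 (10 mol %), 3,3′-bis(2,4,6-triisopropylphenyl)-BINOL hydrogen phosphate (20 mol %, using the enantiomer that gives (3R)-9), Cs2CO3 (1.5 equiv), PhI (4 equiv), p-xylene, 130 °C, Ar
Reagents that add atoms: none
Why: The deprotonated amide and the quinoline nitrogen bind divalent palladium as an N,N-chelate that places the metal over the β-methylene, and a concerted metalation–deprotonation with the chiral phosphate as internal base removes one of the two enantiotopic benzylic hydrogens to give a five-membered palladacycle. Oxidative addition of 8 gives tetravalent palladium, C–C reductive elimination forms the C3–phenyl bond, and protonation of the amide frees 9 while Cs2CO3 takes up the iodide. The closest known reaction type is the 8-aminoquinoline-directed, palladium-catalysed enantioselective arylation of the benzylic methylene of 3-arylpropanamides with aryl iodides under BINOL phosphoric acid or phosphoramide ligands. No ring is closed in the product; the palladacycle is transient. The new stereocentre C3 is set by the catalyst alone: the chiral phosphate on palladium differentiates the two diastereomeric C–H cleavage transition states (and the following oxidative addition, should palladation be reversible). The step needs selection between enantiotopic hydrogens, mono-arylation and site selectivity; the substrate supplies the last two, because C7 and C8a next to C8 carry oxygen so no ortho C(sp2)–H can be palladated, the α-methylene would need a four-membered palladacycle, and after one arylation only a crowded methine hydrogen remains. The 2,6-disubstituted flavonyl group cannot rotate freely in the palladacycle, which should sharpen the difference between the two transition states, and the enantiomeric purity of 9 would be raised by crystallisation if needed.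

Step 6
Reactants: 9 (3R)-3-[5,7-dimethoxy-2-(4-methoxyphenyl)-4-oxo-4H-chromen-8-yl]-3-phenyl-N-(quinolin-8-yl)propanamide
Product: 11 (10R)-5-hydroxy-2-(4-hydroxyphenyl)-10-phenyl-9,10-dihydro-4H,8H-pyrano[2,3-f]chromene-4,8-dione, via triphenol amide 10 (not isolated)
Conditions: BBr3 (12 equiv), CH2Cl2, −78 → 40 °C; H2O quench, solvent exchange; TsOH·H2O (3 equiv), 1,4-dioxane, 80 °C
Reagents that add atoms: none
Why: Lewis-acid cleavage of the three aryl methyl ethers under anhydrous conditions (no hydrolytic pyrone opening), then acid-promoted N→O acyl transfer in which the freed 7-hydroxyl adds to the protonated amide, closes the six-membered lactone and expels 8-aminoquinolinium; the stereocentre is β to the carbonyl, not enolisable, and should be untouched.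

Step 7
Reactants: 11 (10R)-5-hydroxy-2-(4-hydroxyphenyl)-10-phenyl-9,10-dihydro-4H,8H-pyrano[2,3-f]chromene-4,8-dione
Product: 12 (3R)-3-[5,7-dihydroxy-2-(4-hydroxyphenyl)-4-oxo-4H-chromen-8-yl]-3-phenylpropanoic acid
Conditions: LiOH·H2O (5 equiv), degassed THF–H2O (2:1), 0 °C → rt, Ar; then 1 M HCl to pH 3–4 at 0 °C, EtOAc extraction, evaporation without heating
Reagents that add atoms: lithium hydroxide, [Li+].[OH-]
Why: Hydrolysis of an aryl ester (lactone opening), which hydroxide should effect at 0 °C without touching the pyrone; exclusion of air protects the polyphenolate, and cold mild acidification keeps the hydroxy acid from closing again.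

## Compound list

1 | 5,7-dimethoxy-2-(4-methoxyphenyl)-4H-chromen-4-one (5,7,4′-trimethoxyflavone) | COc1ccc(-c2cc(=O)c3c(OC)cc(OC)cc3o2)cc1 | starting material
2 | 8-iodo-5,7-dimethoxy-2-(4-methoxyphenyl)-4H-chromen-4-one | COc1ccc(-c2cc(=O)c3c(OC)cc(OC)c(I)c3o2)cc1 | intermediate
3 | (3-ethoxy-3-oxopropyl)zinc bromide | CCOC(=O)CC[Zn]Br | starting material
4 | ethyl 3-[5,7-dimethoxy-2-(4-methoxyphenyl)-4-oxo-4H-chromen-8-yl]propanoate | CCOC(=O)CCc1c(OC)cc(OC)c2c(=O)cc(-c3ccc(OC)cc3)oc12 | intermediate
5 | 3-[5,7-dimethoxy-2-(4-methoxyphenyl)-4-oxo-4H-chromen-8-yl]propanoic acid | OC(=O)CCc1c(OC)cc(OC)c2c(=O)cc(-c3ccc(OC)cc3)oc12 | intermediate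
6 | quinolin-8-amine (8-aminoquinoline) | Nc1cccc2cccnc12 | starting material
7 | 3-[5,7-dimethoxy-2-(4-methoxyphenyl)-4-oxo-4H-chromen-8-yl]-N-(quinolin-8-yl)propanamide | O=C(CCc1c(OC)cc(OC)c2c(=O)cc(-c3ccc(OC)cc3)oc12)Nc1cccc2cccnc12 | intermediate
8 | iodobenzene | Ic1ccccc1 | starting material
9 | (3R)-3-[5,7-dimethoxy-2-(4-methoxyphenyl)-4-oxo-4H-chromen-8-yl]-3-phenyl-N-(quinolin-8-yl)propanamide | O=C(C[C@H](c1ccccc1)c1c(OC)cc(OC)c2c(=O)cc(-c3ccc(OC)cc3)oc12)Nc1cccc2cccnc12 | intermediate
10 | (3R)-3-[5,7-dihydroxy-2-(4-hydroxyphenyl)-4-oxo-4H-chromen-8-yl]-3-phenyl-N-(quinolin-8-yl)propanamide | O=C(C[C@H](c1ccccc1)c1c(O)cc(O)c2c(=O)cc(-c3ccc(O)cc3)oc12)Nc1cccc2cccnc12 | intermediate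
11 | (10R)-5-hydroxy-2-(4-hydroxyphenyl)-10-phenyl-9,10-dihydro-4H,8H-pyrano[2,3-f]chromene-4,8-dione | O=C1C[C@H](c2ccccc2)c2c(O1)cc(O)c1c(=O)cc(-c3ccc(O)cc3)oc21 | intermediate
12 | (3R)-3-[5,7-dihydroxy-2-(4-hydroxyphenyl)-4-oxo-4H-chromen-8-yl]-3-phenylpropanoic acid | O=C(O)C[C@H](c1ccccc1)c1c(O)cc(O)c2c(=O)cc(-c3ccc(O)cc3)oc12 | target

## Step count and risks

Total step count: 7. Longest linear sequence: 7 steps (1 to 12).

**Step 5 (key step).** Three things may go wrong.
- Palladation may be slow at a methylene attached to a 2,6-disubstituted aryl group, and the C4 carbonyl/5-methoxy pair may sequester palladium.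
- Discrimination of the enantiotopic hydrogens may be insufficient, because the known ligand systems were tuned on unhindered 3-arylpropanamides.
- Further arylation may occur at an ortho C–H of the new phenyl ring through a six-membered palladacycle once the methylene is consumed.

The fallback leaves C–H activation and sets the stereocentre by conjugate addition. It sets out from iodide 2. A Mizoroki–Heck reaction with tert-butyl acrylate (Pd(OAc)2, P(o-tol)3, Et3N, DMF, 100 °C) would give tert-butyl (2E)-3-[5,7-dimethoxy-2-(4-methoxyphenyl)-4-oxo-4H-chromen-8-yl]prop-2-enoate F1. Asymmetric 1,4-addition of phenylboronic acid, catalysed by monovalent rhodium ([RhCl(C2H4)2]2 with a chiral diene ligand of the antipode that gives the 3R product, aqueous KOH, 1,4-dioxane), would give tert-butyl (3R)-3-[5,7-dimethoxy-2-(4-methoxyphenyl)-4-oxo-4H-chromen-8-yl]-3-phenylpropanoate F2. The pyrone enone, a β-aryl vinylogous ester, should not accept the aryl group. BBr3 then removes the tert-butyl group and the three methyl ethers, and the acid stage of step 6 closes the hydroxy acid to lactone 11, where the route is rejoined.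

**Step 6.** Three things may go wrong.
- Ether cleavage at O7 and O4′ may be incomplete, because the basic quinoline and the amide tie up BBr3 and partly demethylated borates precipitate.
- The N→O acyl transfer may be slow, since an anilide is a poor electrophile.
- With heat and water, the pyrone may open and re-close onto the 5-hydroxyl, moving the side chain from C8 to C6, or the stereocentre may erode through reversible acid-mediated dealkylation of ring A.

The fallback removes the auxiliary before the phenols are freed. It sets out from 9. Boc2O and DMAP in MeCN would give tert-butyl N-{(3R)-3-[5,7-dimethoxy-2-(4-methoxyphenyl)-4-oxo-4H-chromen-8-yl]-3-phenylpropanoyl}-N-(quinolin-8-yl)carbamate F3. LiOH/H2O2 in THF–H2O at 0 °C would cleave the twisted acyl carbamate to (3R)-3-[5,7-dimethoxy-2-(4-methoxyphenyl)-4-oxo-4H-chromen-8-yl]-3-phenylpropanoic acid F4. BBr3 on F4, followed by a brief acid treatment, gives lactone 11, where the route is rejoined. Closing a free acid onto the phenol needs much milder acid than displacing the anilide.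

**Step 2.** Oxidative addition and transmetalation may be slow at the electron-rich, di-ortho-substituted iodide, leading to protodeiodination back to 1 and homocoupling. β-Hydride elimination from the alkylpalladium intermediate may give the reduced arene. The fallback builds the chain in two stages and sets out from 2. A Mizoroki–Heck reaction with ethyl acrylate (Pd(OAc)2, P(o-tol)3, Et3N, DMF, 100 °C) would give ethyl (2E)-3-[5,7-dimethoxy-2-(4-methoxyphenyl)-4-oxo-4H-chromen-8-yl]prop-2-enoate F5. Hydrogenation of the side-chain double bond (H2 at 1 atm, Pd/C, EtOAc, rt, stopped after one equivalent, the pyrone C2=C3 bond being reduced far more slowly) returns to the route at ester 4.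

## Further compounds

F1 | step 5 | tert-butyl (2E)-3-[5,7-dimethoxy-2-(4-methoxyphenyl)-4-oxo-4H-chromen-8-yl]prop-2-enoate | CC(C)(C)OC(=O)/C=C/c1c(OC)cc(OC)c2c(=O)cc(-c3ccc(OC)cc3)oc12
F2 | step 5 | tert-butyl (3R)-3-[5,7-dimethoxy-2-(4-methoxyphenyl)-4-oxo-4H-chromen-8-yl]-3-phenylpropanoate | CC(C)(C)OC(=O)C[C@H](c1ccccc1)c1c(OC)cc(OC)c2c(=O)cc(-c3ccc(OC)cc3)oc12
F3 | step 6 | tert-butyl N-{(3R)-3-[5,7-dimethoxy-2-(4-methoxyphenyl)-4-oxo-4H-chromen-8-yl]-3-phenylpropanoyl}-N-(quinolin-8-yl)carbamate | CC(C)(C)OC(=O)N(C(=O)C[C@H](c1ccccc1)c1c(OC)cc(OC)c2c(=O)cc(-c3ccc(OC)cc3)oc12)c1cccc2cccnc12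
F4 | step 6 | (3R)-3-[5,7-dimethoxy-2-(4-methoxyphenyl)-4-oxo-4H-chromen-8-yl]-3-phenylpropanoic acid | OC(=O)C[C@H](c1ccccc1)c1c(OC)cc(OC)c2c(=O)cc(-c3ccc(OC)cc3)oc12
F5 | step 2 | ethyl (2E)-3-[5,7-dimethoxy-2-(4-methoxyphenyl)-4-oxo-4H-chromen-8-yl]prop-2-enoate | CCOC(=O)/C=C/c1c(OC)cc(OC)c2c(=O)cc(-c3ccc(OC)cc3)oc12
A1 | alternative 1 | 5-methoxy-2-(1-phenylethenyl)benzene-1,3-diol | C=C(c1ccccc1)c1c(O)cc(OC)cc1O
A2 | alternative 1 | (4R)-5-hydroxy-7-methoxy-4-phenylchroman-2-one | O=C1C[C@H](c2ccccc2)c2c(O)cc(OC)cc2O1
A3 | alternative 2 | 5-(benzyloxy)-7-methoxy-4-phenyl-2H-chromen-2-one | O=C1C=C(c2ccccc2)c2c(OCc3ccccc3)cc(OC)cc2O1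
A4 | alternative 2 | (4R)-5-(benzyloxy)-7-methoxy-4-phenylchroman-2-one | O=C1C[C@H](c2ccccc2)c2c(OCc3ccccc3)cc(OC)cc2O1
A5 | alternative 3 | (10R)-2-(4-methoxyphenyl)-10-phenyl-9,10-dihydro-4H,8H-pyrano[2,3-f]chromene-4,8-dione | O=C1C[C@H](c2ccccc2)c2c(O1)ccc1c(=O)cc(-c3ccc(OC)cc3)oc21
A6 | alternative 3 | (10R)-5-hydroxy-2-(4-methoxyphenyl)-10-phenyl-9,10-dihydro-4H,8H-pyrano[2,3-f]chromene-4,8-dione | O=C1C[C@H](c2ccccc2)c2c(O1)cc(O)c1c(=O)cc(-c3ccc(OC)cc3)oc21
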